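Late times gave me the handle on these flasks.

| flask | L | Z | remark | time |
|---|---|---|---|---|
| alpha | 0.20 M | 28 mM | run made earlier |  |
| theta | 0.45 M | 28 mM | run made earlier |  |
| red | 0.30 M | 28 mM |  | 15 h |
| grey | 0.30 M | 28 mM |  | 4.0 h |

- alpha (time / h: D / %): 1.33: 1.7; 2.00: 1.4; 3.00: 2.8; 5.00: 5.6; 8.00: 9.1; 12.0: 13.7; 20.0: 21.2
- theta (time / h: D / %): 1.00: 0.7; 3.00: 3.5; 5.00: 6.8; 8.00: 11.1; 10.0: 13.3; 15.0: 18.8; 20.0: 23.1

(scatter of a reading: 0.3 percentage points)

- which of the two ends with the longer chains by the average number of monomer units in a chain (chains begun, living or dead) ("neither" if they lie within 10%) (red / grey / neither)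
- average number of monomer units in a chain (chains begun, living or dead) at the end, red
- average number of monomer units in a chain (chains begun, living or dead) at the end, grey

- the average divides the monomer in chains by the number of chains begun, living and dead together
- what was read earlier has a scatter of 0.3 percentage points, one standard deviation
- the earlier runs do not show the number of chains; that part of a forecast is a guess

Between the late readings, alpha lost 0.0114 h⁻¹ of its L and theta 0.0120 h⁻¹, although theta held 2.25 times the L. So the rate looked pseudo-first-order in L, and the concentration behind the coefficient was not L. I called the mean, 0.0117 h⁻¹, the late coefficient: the fraction of L passing into D per hour.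

Run from the start, it gave D of 16.1% in red and 4.56% in grey, or 48.2 mM and 13.7 mM. The average is D over chains begun. Chains begun could not pass the charged Z, so on this estimate of D red held at least 1.72 units a chain. Grey's 0.489 fell under one, so its floor was a chain's own first unit.

From above I had a guess. If the D read in alpha at 2.00 h, 2.80 mM, were first units, and chains begun stay in the count, red stopped at 17.2 and grey at 4.89. I took the middle by ratio: 5.44 for red and 2.21 for grey.

The forecast said red, with 12 for red (range 6 to 28) and 6.5 for grey (range 3 to 11). It said plainly: “Chain number is a guess.” Its red lay inside my bracket, but its grey lay above my ceiling.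

The flask gave red: 3.35 in red and 2.28 in grey.

    L + E → G + D (k = 0.520 M⁻¹ h⁻¹)
    L + G → D + G, rate k2*[G]*[L] (k = 2.80 M⁻¹ h⁻¹)
    2 G → J (k = 36.0 M⁻¹ h⁻¹)
    Z ⇌ E (K = 0.730, k = 1.10 h⁻¹)

In red at 15.0 h, L passed into D 3.5 times as fast by the growing step L into D as by the starting step L + E into G + D, and red then held 17.9% of D against the 16.1% of the late coefficient. For the neighbour flask, red with 0.12 M of L, the late coefficient gave 16.1% again, and that flask ended with 15.3% of D.

(The readings were generated by integration on assumed constants, noise included.)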